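**Retrosynthetic overview**
- Last step is global desilylation; before it, both tetrahydrofuran rings of the furofuran (C8–C8' and C7'–O9 bonds) are closed in one visible-light titanocene/photoredox cycloisomerisation of an epoxy cinnamyl ether (ring A first, ring B in the same operation).
- The epoxy cinnamyl ether comes from cross-metathesis of a styrene carrying rings B and C (the complete 8''-O-4 unit) with an allyl ether carrying ring A and the epoxide.
- Styrene fragment: C8''–O bond by Mitsunobu inversion of L-serine-derived methyl (S)-glycerate with 4-vinylsyringol; C7''–aryl bond by Grignard acylation; erythro C7'' by chelation-controlled reduction.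
- Allyl ether fragment: (R)-glycidol → (S)-glycidaldehyde → Felkin–Anh aryl addition → O-allylation. The epoxide carbon sets C7 and is then consumed as the radical site.
- C7 then controls C8, C8' and C7' in the cyclisation; no chiral catalyst, reagent or auxiliary is used.

Assumption: methyl (S)-glycerate and (R)-glycidol are bought enantiopure; silyl chlorides, allyl bromide and the Wittig salt are commodity reagents.

---

**Step 1**
Reactants: 1 methyl (S)-2,3-dihydroxypropanoate; 2 tert-butyldimethylsilyl chloride
Product: 3 methyl (S)-3-(tert-butyldimethylsilyloxy)-2-hydroxypropanoate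
Conditions: TBSCl (1.05 equiv), imidazole, CH2Cl2, −10 → 0 °C
Reagents that add atoms: TBSCl, CC(C)(C)[Si](C)(C)Cl
Why: Selective silylation of the primary over the α-ester secondary hydroxyl; the stereocentre is untouched.

**Step 2**
Reactants: 4 syringaldehyde; 5 methyltriphenylphosphonium bromide
Product: 6 2,6-dimethoxy-4-vinylphenol (4-vinylsyringol)
Conditions: Ph3PCH3Br (2.5 equiv), KOtBu (2.6 equiv), THF, 0 °C → rt; used promptly (BHT)
Reagents that add atoms: methyltriphenylphosphonium bromide (CH2 unit), C[P+](c1ccccc1)(c1ccccc1)c1ccccc1.[Br-]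
Why: Wittig methylenation with excess ylide tolerates the phenoxide and gives the vinylphenol directly.

**Step 3**
Reactants: 3; 6
Product: 7 methyl (R)-3-(tert-butyldimethylsilyloxy)-2-(2,6-dimethoxy-4-vinylphenoxy)propanoate
Conditions: PPh3, DIAD, toluene/THF, 0 °C → rt
Reagents that add atoms: none
Why: Mitsunobu etherification of an α-hydroxy ester with a phenol (pKa ≈ 10) proceeds by clean SN2 inversion, converting the (S)-carbinol into the (R)-aryl ether that becomes C8''.

**Step 4**
Reactants: 8 4-bromo-2-methoxyphenol; 9 triisopropylsilyl chloride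
Product: 10 (4-bromo-2-methoxyphenoxy)triisopropylsilane
Conditions: TIPSCl, imidazole, DMF, rt
Reagents that add atoms: TIPSCl, CC(C)[Si](Cl)(C(C)C)C(C)C
Why: Standard phenol silylation; the TIPS ether survives Mg/Li reagents and alkoxides and is removed by fluoride at the end.

**Step 5**
Reactants: 7; 10
Product: 11 (R)-3-(tert-butyldimethylsilyloxy)-2-(2,6-dimethoxy-4-vinylphenoxy)-1-[3-methoxy-4-(triisopropylsilyloxy)phenyl]propan-1-one
Conditions: MeNH(OMe)·HCl (1.5 equiv), i-PrMgCl (3 equiv), THF, −20 °C; then ArMgBr (from 10, Mg, THF; 2 equiv), −20 → 0 °C; cold NH4Cl quench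
Reagents that add atoms: none
Why: One-pot ester → Weinreb amide → ketone (magnesium-amide aminolysis, then Grignard acylation stopping at the chelated tetrahedral intermediate); the weakly basic, cold conditions preserve the α-aryloxy stereocentre and the styrene is inert.

**Step 6**
Reactants: 11
Product: 12 (1S,2R)-3-(tert-butyldimethylsilyloxy)-2-(2,6-dimethoxy-4-vinylphenoxy)-1-[3-methoxy-4-(triisopropylsilyloxy)phenyl]propan-1-ol (erythro)
Conditions: Zn(BH4)2, Et2O, −30 → 0 °C
Reagents that add atoms: none
Why: Chelation-controlled (Cram-chelate) reduction: Zn bridges the carbonyl and α-aryloxy oxygens and hydride enters from the α-H face, giving the anti (erythro) 7''S alcohol from the 8''R ketone; the OTBS group does not chelate.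

**Step 7**
Reactants: 12; 13 tert-butyldimethylsilyl triflate
Product: 14 the C7''-O-TBS ether of 12
Conditions: TBSOTf, 2,6-lutidine, CH2Cl2, −78 → 0 °C
Reagents that add atoms: TBSOTf, CC(C)(C)[Si](C)(C)OS(=O)(=O)C(F)(F)F
Why: Silylation of the hindered benzylic alcohol removes the last protic group before the titanium step; no stereocentre is affected.

**Step 8**
Reactants: 15 (R)-glycidol
Product: 16 (S)-oxirane-2-carbaldehyde
Conditions: Dess–Martin periodinane, NaHCO3, CH2Cl2, 0 °C; filter, bulb-to-bulb distil, use at once as a CH2Cl2 solution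
Reagents that add atoms: none
Why: Buffered Dess–Martin oxidation gives the epoxy aldehyde without epimerisation (the descriptor changes R → S only through CIP priorities).

**Step 9**
Reactants: 16; 10
Product: 17 (R)-[3-methoxy-4-(triisopropylsilyloxy)phenyl][(S)-oxiran-2-yl]methanol (anti)
Conditions: 10, n-BuLi, THF, −78 °C; ClTi(OiPr)3; then 16, −78 → −30 °C; chromatographic removal of the minor syn isomer
Reagents that add atoms: none
Why: Felkin–Anh addition of the non-chelating aryltitanium triisopropoxide anti to the epoxide C–O bond gives the (1R,2S) epoxy alcohol, so the purchased epoxide centre sets C7.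

**Step 10**
Reactants: 17; 18 allyl bromide
Product: 19 the O-allyl ether of 17, (1R,2S)
Conditions: NaH, allyl bromide, Bu4NI (cat.), THF, 0 °C → rt
Reagents that add atoms: allyl bromide, C=CCBr
Why: Williamson etherification under cold aprotic conditions, where alkylation outpaces Payne rearrangement; the TIPS aryl ether resists the alkoxide.

**Step 11**
Reactants: 14; 19 (3 equiv)
Product: 20 the (E)-cinnamyl ether joining 14 and 19 (ring A–CH(epoxide)–O–CH2–CH=CH–ring B)
Conditions: Hoveyda–Grubbs II (7.5 mol %), 1,4-benzoquinone (10 mol %), CH2Cl2, 40 °C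
Reagents that add atoms: none
Why: Olefin cross-metathesis of an unhindered electron-rich styrene with an allyl ether is E-selective; benzoquinone suppresses Ru–H allyl-ether isomerisation, and the epoxide and silyl ethers are inert.

**Step 12**
Reactants: 20
Product: 21 tetra-silylated hedyotol C (ring A O-TIPS, ring C O-TIPS, C7''-O-TBS, C9''-O-TBS; furofuran 7S,8R,8'R,7'S)
Conditions: Cp2TiCl2 (20 mol %), Zn dust (20 mol %, priming), 4CzIPN (2 mol %), THF (0.05 M), degassed, 450 nm LEDs, rt
Reagents that add atoms: none
Why: Proposed new method: a redox-neutral photo-titanocene radical–polar crossover cycloisomerisation. Cp2Ti(III)Cl opens the epoxide to the secondary C8 radical and a Ti(IV)–O9 alkoxide; 5-exo-trig addition to the styrene through a Beckwith–Houk chair (C7 aryl pseudo-equatorial) forms C8–C8' with 7,8-trans/8,8'-cis geometry; the benzylic C7' radical (free or Ti(III)-capped) is oxidised by photoexcited 4CzIPN or 4CzIPN•+ to the p-alkoxybenzyl cation, which the tethered titanium alkoxide captures on the convex face (exo aryl, 7'S); 4CzIPN•− returns the electron to Ti(IV), so no stoichiometric redox reagent is consumed. The closest known chemistry is the stoichiometric Cp2TiCl epoxy-ether radical cyclisation followed by I2-induced closure to furofurans, together with photoredox–titanocene epoxide openings and photoredox radical–polar crossover etherification of styrenes.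

**Step 13**
Reactants: 21
Product: 22 hedyotol C
Conditions: TBAF/AcOH (1:1, 6 equiv), THF, 0 °C → rt
Reagents that add atoms: none
Why: Buffered fluoride cleaves the two aryl TIPS and two alkyl TBS ethers without the base or acid that could epimerise the benzylic furofuran ethers or ionise C7''.

---

**Compound list**
1 | methyl (S)-glycerate | COC(=O)[C@@H](O)CO | starting material
2 | TBSCl | CC(C)(C)[Si](C)(C)Cl | starting material (reagent)
3 | methyl (S)-3-(TBSO)-2-hydroxypropanoate | COC(=O)[C@@H](O)CO[Si](C)(C)C(C)(C)C | intermediate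
4 | syringaldehyde | COc1cc(C=O)cc(OC)c1O | starting material
5 | methyltriphenylphosphonium bromide | C[P+](c1ccccc1)(c1ccccc1)c1ccccc1.[Br-] | starting material (reagent)
6 | 2,6-dimethoxy-4-vinylphenol | C=Cc1cc(OC)c(O)c(OC)c1 | intermediate
7 | methyl (R)-2-aryloxy-3-(TBSO)propanoate | COC(=O)[C@H](Oc1c(OC)cc(C=C)cc1OC)CO[Si](C)(C)C(C)(C)C | intermediate
8 | 4-bromo-2-methoxyphenol | COc1cc(Br)ccc1O | starting material
9 | TIPSCl | CC(C)[Si](Cl)(C(C)C)C(C)C | starting material (reagent)
10 | (4-bromo-2-methoxyphenoxy)triisopropylsilane | COc1cc(Br)ccc1O[Si](C(C)C)(C(C)C)C(C)C | intermediate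
11 | (R)-α-aryloxy aryl ketone | COc1cc(C(=O)[C@H](Oc2c(OC)cc(C=C)cc2OC)CO[Si](C)(C)C(C)(C)C)ccc1O[Si](C(C)C)(C(C)C)C(C)C | intermediate
12 | (1S,2R)-erythro alcohol | C=Cc1cc(OC)c(O[C@H](CO[Si](C)(C)C(C)(C)C)[C@@H](O)c2ccc(O[Si](C(C)C)(C(C)C)C(C)C)c(OC)c2)c(OC)c1 | intermediate
13 | TBSOTf | CC(C)(C)[Si](C)(C)OS(=O)(=O)C(F)(F)F | starting material (reagent)
14 | fully silylated styrene (rings B + C) | C=Cc1cc(OC)c(O[C@H](CO[Si](C)(C)C(C)(C)C)[C@@H](O[Si](C)(C)C(C)(C)C)c2ccc(O[Si](C(C)C)(C(C)C)C(C)C)c(OC)c2)c(OC)c1 | intermediate
15 | (R)-glycidol | OC[C@@H]1CO1 | starting material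
16 | (S)-oxirane-2-carbaldehyde | O=C[C@@H]1CO1 | intermediate
17 | (1R,2S)-aryl epoxy alcohol | COc1cc([C@@H](O)[C@@H]2CO2)ccc1O[Si](C(C)C)(C(C)C)C(C)C | intermediate
18 | allyl bromide | C=CCBr | starting material (reagent)
19 | allyl ether of 17 | COc1cc([C@@H](OCC=C)[C@@H]2CO2)ccc1O[Si](C(C)C)(C(C)C)C(C)C | intermediate
20 | (E)-epoxy cinnamyl ether | COc1cc([C@@H](OC/C=C/c2cc(OC)c(O[C@H](CO[Si](C)(C)C(C)(C)C)[C@@H](O[Si](C)(C)C(C)(C)C)c3ccc(O[Si](C(C)C)(C(C)C)C(C)C)c(OC)c3)c(OC)c2)[C@@H]2CO2)ccc1O[Si](C(C)C)(C(C)C)C(C)C | intermediate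
21 | tetra-silyl hedyotol C | COc1cc([C@H]2OC[C@H]3[C@@H]2CO[C@@H]3c2cc(OC)c(O[C@H](CO[Si](C)(C)C(C)(C)C)[C@@H](O[Si](C)(C)C(C)(C)C)c3ccc(O[Si](C(C)C)(C(C)C)C(C)C)c(OC)c3)c(OC)c2)ccc1O[Si](C(C)C)(C(C)C)C(C)C | intermediate
22 | hedyotol C | COc1cc([C@H]2OC[C@H]3[C@@H]2CO[C@@H]3c2cc(OC)c(O[C@H](CO)[C@@H](O)c3ccc(O)c(OC)c3)c(OC)c2)ccc1O | target

---

**Total step count:** 13
**Longest linear sequence:** 8 (steps 1, 3, 5, 6, 7, 11, 12, 13)

**Three steps most likely to fail**
1. Step 12 (proposed photo-titanocene cycloisomerisation): turnover depends on photo-oxidation of the benzylic radical/benzyl–Ti species competing with unproductive Ti(III)/photocatalyst back-electron transfer. Fallback (known chemistry): stoichiometric Cp2TiCl (Cp2TiCl2/Zn, THF, rt) radical cyclisation of 20 followed by I2-induced closure to the furofuran.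
2. Step 9 (aryl addition to glycidaldehyde): the aldehyde is volatile and the anti:syn ratio may be modest. Fallback: use (S)-glyceraldehyde acetonide (from (R)-solketal) for the anti-selective aryltitanium addition, then O-allylate, hydrolyse the acetonide and close the diol to the epoxide (TsCl, then base), reaching the same 19 in two extra steps.
3. Step 11 (fragment cross-metathesis): styrene homodimerisation or allyl-ether isomerisation may limit yield with the valuable styrene 14. Fallback: join the fragments by allylic substitution instead, i.e. cross-metathesise 14 with excess (Z)-but-2-ene-1,4-diyl diacetate to the cinnamyl acetate and couple it with the zinc alkoxide of 17 under Pd(0) (Tsuji–Trost O-allylation).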